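Plan (labdane numbering: ring A = C1–C5, C10; ring B = C5–C10)
- Retrosynthesis: cut the C2–O angelate and return C15 to the alcohol level. Cut C10–C20, so the angular methyl comes from conjugate addition to a 1(10)-en-2-one. Cut C1–C2 and C5–C10 together. Then cut C5–C6 (alkylation) and C9–C10 (ene reaction).
- Enabling feature: in ring A the run C2(O)–C3H2–C4(CH3)2–C5H is the carbon set of a 2-substituted 3,3-dimethylcyclobutanone, with an extra C2–C5 bond as a temporary ring. C1/C10 is a two-carbon alkyne unit hung on C9. Inserting the alkyne into the C2–C5 bond makes ring B and ring A at once and leaves the oxygen on C2.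
- Forward order: citronellol; ene reaction (C9–C10); O-allylation and metathesis to a temporary dihydropyran that locks C7=C8 as Z; base fragmentation to the Z-enynol; bromide; hydrazone alkylation (C5–C6); rhodium insertion (rings B and A); methyl cuprate (C20); reduction; angelate; C15 oxidation.
- Stereochemistry: C13 comes from (R)-citronellol, C9 from the (S)-BINOL titanium ene reaction, and C5 from SAMP. C10 comes from cuprate attack on the face that bears H5 and H9, which gives the cis fusion. C2 is set as the equatorial alcohol, and the Z ester comes from angelic acid.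

Key step: step 12

Assumption: the SMILES is read literally as 2S,5R,9R,10S,13R, a cis-fused decalin with H5, H9 and the C10 methyl on one face (called beta) and the C9 chain and the C2 oxygen on the other; the senses of induction of (S)-BINOL titanium and of SAMP are taken from their established models.

Step 1
Reactants: 1 (R)-citronellol
Product: 2 (R)-citronellyl tert-butyldiphenylsilyl (TBDPS) ether
Conditions: TBDPSCl, imidazole, DMF, 0 °C to rt
Reagents that add atoms: tert-butyl(chloro)diphenylsilane, CC(C)(C)[Si](Cl)(c1ccccc1)c1ccccc1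
Why: Silyl ether formation at the only hydroxyl group masks C15 at the alcohol level through the basic, hydridic and organometallic steps, and C13 (R) comes unchanged from the chiral pool.

Step 2
Reactants: 2 TBDPS ether; 3 ethyl glyoxylate
Product: 4 ethyl (2S,3R,6R)-8-(TBDPS-oxy)-2-hydroxy-6-methyl-3-(prop-1-en-2-yl)octanoate (syn adduct; ester C = C1, carbinol C = C10, branched C = C9)
Conditions: TiCl2(OiPr)2 (10 mol %), (S)-BINOL (10 mol %), 4 Å molecular sieves, CH2Cl2, −30 °C
Reagents that add atoms: none
Why: Catalytic asymmetric glyoxylate-ene (carbonyl-ene) reaction, known for trisubstituted alkenes: the C–C bond forms at the less substituted alkene carbon C9 with hydrogen transfer from a geminal methyl group, the (S)-BINOL titanium complex sets the carbinol carbon C10 as S, the syn-selective cyclic transition state relays this to 9R, and any anti isomer is removed by chromatography.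

Step 3
Reactants: 4 ene adduct; 5 allyl bromide
Product: 6 ethyl (2S,3R,6R)-2-(allyloxy)-8-(TBDPS-oxy)-6-methyl-3-(prop-1-en-2-yl)octanoate
Conditions: Ag2O, 4 Å molecular sieves, Et2O, 35 °C, dark
Reagents that add atoms: none
Why: Williamson-type O-allylation under neutral Ag2O activation avoids enolate chemistry of the alpha-hydroxy ester and brings in C6 and C7.

Step 4
Reactants: 6 allyl ether
Product: 7 ethyl (2S,3R)-3-[(3R)-5-(TBDPS-oxy)-3-methylpentyl]-4-methyl-3,6-dihydro-2H-pyran-2-carboxylate
Conditions: second-generation Grubbs catalyst (H2IMes)(PCy3)Cl2Ru=CHPh (5 mol %), CH2Cl2 (0.01 M), 40 °C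
Reagents that add atoms: none
Why: Ring-closing metathesis of the allyl ether alkene with the isopropenyl group gives a six-membered temporary ring that can hold the new trisubstituted C7=C8 bond only with C6 and C9 cis, which fixes the Z geometry that ring B will need.

Step 5
Reactants: 7 dihydropyran ester
Product: 8 {(2S,3R)-3-[(3R)-5-(TBDPS-oxy)-3-methylpentyl]-4-methyl-3,6-dihydro-2H-pyran-2-yl}methanol
Conditions: LiAlH4, Et2O, 0 °C; aqueous work-up
Reagents that add atoms: none
Why: Ester reduction with LiAlH4 leaves the silyl ether, the ring ether and the alkene untouched.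

Step 6
Reactants: 8 primary alcohol
Product: 9 (2S,3R)-2-(chloromethyl)-3-[(3R)-5-(TBDPS-oxy)-3-methylpentyl]-4-methyl-3,6-dihydro-2H-pyran
Conditions: PPh3, CCl4, 70 °C
Reagents that add atoms: carbon tetrachloride, ClC(Cl)(Cl)Cl
Why: The Appel reaction turns the primary alcohol into the chloride under neutral conditions without touching C9 or C10.

Step 7
Reactants: 9 chloride
Product: 12 (2Z,4R,7R)-9-(TBDPS-oxy)-3,7-dimethyl-4-[(trimethylsilyl)ethynyl]non-2-en-1-ol, via dilithium alkoxide acetylide 10 (not isolated), via bis-silylated enynol 11 (not isolated)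
Conditions: LiN(iPr)2 (LDA, 4 equiv), THF, −78 to 0 °C; Me3SiCl, −78 °C to rt; then 1 M citric acid, MeOH
Reagents that add atoms: chlorotrimethylsilane, C[Si](C)(C)Cl
Why: Base-induced double elimination of a beta-alkoxy alkyl chloride (the tetrahydrofurfuryl chloride to pentynol type) expels HCl and then the ring alkoxide, which opens the temporary ring, turns C10–C1 into the alkyne, erases the auxiliary C10 stereocentre and frees the Z allylic alkoxide, after which silylation caps C1 and mild acid removes only the O-silyl group.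

Step 8
Reactants: 12 Z-allylic alcohol
Product: 13 (2Z,4R,7R)-1-bromo-9-(TBDPS-oxy)-3,7-dimethyl-4-[(trimethylsilyl)ethynyl]non-2-ene
Conditions: CBr4, PPh3, 2,6-lutidine, CH2Cl2, −20 °C
Reagents that add atoms: carbon tetrabromide, BrC(Br)(Br)Br
Why: The Appel bromination of a primary allylic alcohol at low temperature proceeds by SN2 displacement and keeps the Z geometry.

Step 9
Reactants: 14 3,3-dimethylcyclobutanone; 15 SAMP, (S)-1-amino-2-(methoxymethyl)pyrrolidine
Product: 16 SAMP hydrazone of 3,3-dimethylcyclobutanone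
Conditions: cyclohexane, reflux, water separator
Reagents that add atoms: none
Why: Hydrazone condensation with a strained and therefore electrophilic ketone installs the chiral auxiliary, and the two alpha positions of the symmetric ketone are equivalent.

Step 10
Reactants: 16 SAMP hydrazone; 13 allylic bromide
Product: 18 SAMP hydrazone of ketone 19 (5R), via lithiated hydrazone 17 (not isolated)
Conditions: LiN(iPr)2 (LDA), THF, 0 °C; then 13, −100 °C to rt
Reagents that add atoms: none
Why: SAMP-hydrazone (azaenolate) alkylation forms C5–C6 by SN2 attack on the primary allylic bromide with the Z alkene kept, and the chelated lithium azaenolate is attacked on the face left open by the methoxymethylpyrrolidine, which by the model for cyclic ketones gives 5R.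

Step 11
Reactants: 18 alkylated hydrazone
Product: 19 (2R)-2-{(2Z,4R,7R)-9-(TBDPS-oxy)-3,7-dimethyl-4-[(trimethylsilyl)ethynyl]non-2-en-1-yl}-3,3-dimethylcyclobutan-1-one
Conditions: saturated aqueous oxalic acid, Et2O, rt
Reagents that add atoms: water, O
Why: Mild two-phase acid hydrolysis of the hydrazone is known to spare alpha stereocentres, returns the auxiliary, and leaves the silyl alkyne, the silyl ether and the alkene intact.

Step 12
Reactants: 19 cyclobutanone enyne
Product: 20 (4aR,8R)-8-[(3R)-5-(TBDPS-oxy)-3-methylpentyl]-4,4,7-trimethyl-1-(trimethylsilyl)-4,4a,5,8-tetrahydronaphthalen-2(3H)-one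
Conditions: [Rh(cod)2]BF4 (10 mol %), Ph2P(CH2)4PPh2 (dppb, 12 mol %), 1,4-dioxane (0.02 M), 110 °C, closed vessel, Ar
Reagents that add atoms: none
Why: The cationic complex of monovalent rhodium is held by the silyl alkyne next to the ketone, adds oxidatively into the strained C2–C5 bond to give a five-membered acyl alkyl rhodacycle of trivalent rhodium, the alkyne then inserts into the Rh–C5 bond, and reductive elimination joins vinyl carbon C1 to acyl carbon C2 and returns the catalyst. The closest known reaction type is the rhodium-catalysed intramolecular (4+2) carboacylation ("cut and sew") of alkynes and alkenes by C–C activation of cyclobutanones and benzocyclobutenones, which includes saturated cyclobutanones that carry the tether on the alpha carbon. Ring B closes in the insertion as a 6-exo-dig carbometalation (C5 to C10), which the Z geometry of C7=C8 makes possible, and ring A closes in the C(sp2)–C(acyl) reductive elimination from the seven-membered rhodacycle (C1 to C2), so that the four-membered temporary ring is exchanged for six-membered ring A. No new stereocentre arises: C5 passes from C2 to rhodium to C10 with retention at each stage and C9 and C13 are spectators, so 5R and 9R are carried into 20. The step needs cleavage of the more hindered C2–C5 bond and not of C2–C3, which is secured by the alkyne anchored on C5 that delivers the metal to the proximal bond, while the tether length and the preference of rhodium for the silicon-bearing carbon fix the sense of insertion. The silyl cap on C1 suppresses alkyne oligomerisation and vinylidene formation, the C7=C8 bond cannot compete because its insertion would close a three- or four-membered ring, and the chelating diphosphine in a closed vessel disfavours loss of CO from the acyl intermediate.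

Step 13
Reactants: 20 alpha-silyl enone
Product: 21 (4aR,8R)-8-[(3R)-5-(TBDPS-oxy)-3-methylpentyl]-4,4,7-trimethyl-4,4a,5,8-tetrahydronaphthalen-2(3H)-one
Conditions: Bu4NF (1.1 equiv), AcOH (1.5 equiv), THF, −20 to 0 °C
Reagents that add atoms: none
Why: Fluoride-induced protodesilylation removes the helper from C1 because the C(sp2)–SiMe3 bond next to the carbonyl is far more labile than the hindered TBDPS ether, and the acetic acid buffer prevents the dienolate formation that would scramble C5 and C9.

Step 14
Reactants: 21 enone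
Product: 23 (4aR,8R,8aS)-8-[(3R)-5-(TBDPS-oxy)-3-methylpentyl]-4,4,7,8a-tetramethyl-3,4,4a,5,8,8a-hexahydronaphthalen-2(1H)-one (cis-fused), via trimethylsilyl enol ether 22 (not isolated)
Conditions: MeLi and CuI (gives Me2CuLi, 4 equiv), Me3SiCl, Et2O–THF, −78 to −20 °C; then 1 M HCl, THF, 0 °C
Reagents that add atoms: lithium dimethylcuprate, [Li+].C[Cu-]C
Why: Conjugate addition of a Gilman cuprate accelerated by Me3SiCl delivers C20 to C10 on the face that carries only H5 and H9, away from the C9 side chain and the axial alpha methyl on C4, which matches the known preference of 1(10)-octal-2-ones for cis-fused angular methylation and sets 10S.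

Step 15
Reactants: 23 cis-decalone
Product: 24 (2S,4aR,8R,8aS)-8-[(3R)-5-(TBDPS-oxy)-3-methylpentyl]-4,4,7,8a-tetramethyl-1,2,3,4,4a,5,8,8a-octahydronaphthalen-2-ol
Conditions: SmI2, H2O, Et3N, THF, rt
Reagents that add atoms: none
Why: Single-electron (ketyl) reduction under protic conditions gives the more stable alcohol, and since the beta face of C2 in the favoured chair of ring A is flanked by the axial methyl groups on C4 and C10, the equatorial alpha alcohol (2S) results, whereas bulky hydrides would give the axial epimer.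

Step 16
Reactants: 24 alcohol; 25 angelic acid
Product: 27 2-O-angeloyl derivative of 24 (Z ester retained), via mixed anhydride 26 (not isolated)
Conditions: 2,4,6-trichlorobenzoyl chloride, Et3N, toluene, rt; then 24, 80 °C, no DMAP
Reagents that add atoms: none
Why: Yamaguchi-type mixed anhydride acylation without a nucleophilic catalyst is the established way to transfer the angeloyl group with its Z geometry intact, and it takes place with retention at C2.

Step 17
Reactants: 27 angelate silyl ether
Product: 28 primary alcohol (C15–OH) of the angelate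
Conditions: HF·pyridine, pyridine, THF, 0 °C to rt
Reagents that add atoms: none
Why: Fluoride cleavage of the silyl ether under mildly acidic buffered conditions leaves the angelate and the trisubstituted alkene unchanged.

Step 18
Reactants: 28 primary alcohol
Product: 30 target acid CNP0248298.1, via aldehyde 29 (not isolated)
Conditions: TEMPO (20 mol %), PhI(OAc)2 (2.5 equiv), MeCN–aqueous pH 7 buffer, rt
Reagents that add atoms: water, O
Why: Oxoammonium (TEMPO) oxidation with PhI(OAc)2 in aqueous medium takes the primary alcohol through the aldehyde hydrate to the acid without touching the alkenes, the ester or any stereocentre.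

Compound list
1 | (R)-citronellol | CC(C)=CCC[C@@H](C)CCO | starting material
2 | (R)-citronellyl TBDPS ether | CC(C)=CCC[C@@H](C)CCO[Si](c1ccccc1)(c1ccccc1)C(C)(C)C | intermediate
3 | ethyl glyoxylate | CCOC(=O)C=O | starting material
4 | ethyl (2S,3R,6R)-8-(TBDPS-oxy)-2-hydroxy-6-methyl-3-(prop-1-en-2-yl)octanoate | CCOC(=O)[C@@H](O)[C@H](CC[C@@H](C)CCO[Si](c1ccccc1)(c1ccccc1)C(C)(C)C)C(C)=C | intermediate
5 | allyl bromide | C=CCBr | starting material
6 | ethyl (2S,3R,6R)-2-(allyloxy)-8-(TBDPS-oxy)-6-methyl-3-(prop-1-en-2-yl)octanoate | CCOC(=O)[C@@H](OCC=C)[C@H](CC[C@@H](C)CCO[Si](c1ccccc1)(c1ccccc1)C(C)(C)C)C(C)=C | intermediate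
7 | ethyl (2S,3R)-3-[(3R)-5-(TBDPS-oxy)-3-methylpentyl]-4-methyl-3,6-dihydro-2H-pyran-2-carboxylate | CCOC(=O)[C@H]1OCC=C(C)[C@H]1CC[C@@H](C)CCO[Si](c2ccccc2)(c2ccccc2)C(C)(C)C | intermediate
8 | {(2S,3R)-3-[(3R)-5-(TBDPS-oxy)-3-methylpentyl]-4-methyl-3,6-dihydro-2H-pyran-2-yl}methanol | OC[C@H]1OCC=C(C)[C@H]1CC[C@@H](C)CCO[Si](c2ccccc2)(c2ccccc2)C(C)(C)C | intermediate
9 | (2S,3R)-2-(chloromethyl)-3-[(3R)-5-(TBDPS-oxy)-3-methylpentyl]-4-methyl-3,6-dihydro-2H-pyran | ClC[C@H]1OCC=C(C)[C@H]1CC[C@@H](C)CCO[Si](c2ccccc2)(c2ccccc2)C(C)(C)C | intermediate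
10 | dilithium alkoxide acetylide of the Z-enynol | [Li+].[Li+].[O-]C/C=C(/C)[C@@H](CC[C@@H](C)CCO[Si](c1ccccc1)(c1ccccc1)C(C)(C)C)C#[C-] | intermediate
11 | O,C-bis(trimethylsilyl) Z-enynol | C[Si](C)(C)OC/C=C(/C)[C@@H](CC[C@@H](C)CCO[Si](c1ccccc1)(c1ccccc1)C(C)(C)C)C#C[Si](C)(C)C | intermediate
12 | (2Z,4R,7R)-9-(TBDPS-oxy)-3,7-dimethyl-4-[(trimethylsilyl)ethynyl]non-2-en-1-ol | OC/C=C(/C)[C@@H](CC[C@@H](C)CCO[Si](c1ccccc1)(c1ccccc1)C(C)(C)C)C#C[Si](C)(C)C | intermediate
13 | (2Z,4R,7R)-1-bromo-9-(TBDPS-oxy)-3,7-dimethyl-4-[(trimethylsilyl)ethynyl]non-2-ene | BrC/C=C(/C)[C@@H](CC[C@@H](C)CCO[Si](c1ccccc1)(c1ccccc1)C(C)(C)C)C#C[Si](C)(C)C | intermediate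
14 | 3,3-dimethylcyclobutanone | CC1(C)CC(=O)C1 | starting material
15 | SAMP, (S)-1-amino-2-(methoxymethyl)pyrrolidine | COC[C@@H]1CCCN1N | starting material
16 | SAMP hydrazone of 3,3-dimethylcyclobutanone | COC[C@@H]1CCCN1N=C2CC(C)(C)C2 | intermediate
17 | lithiated SAMP hydrazone (azaenolate) | [Li+].COC[C@@H]1CCCN1[N-]C2=CC(C)(C)C2 | intermediate
18 | SAMP hydrazone of ketone 19 (5R, N–N anti to C5) | COC[C@@H]1CCCN1/N=C2\CC(C)(C)[C@H]2C/C=C(/C)[C@@H](CC[C@@H](C)CCO[Si](c3ccccc3)(c3ccccc3)C(C)(C)C)C#C[Si](C)(C)C | intermediate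
19 | (2R)-2-{(2Z,4R,7R)-9-(TBDPS-oxy)-3,7-dimethyl-4-[(trimethylsilyl)ethynyl]non-2-en-1-yl}-3,3-dimethylcyclobutan-1-one | O=C1CC(C)(C)[C@H]1C/C=C(/C)[C@@H](CC[C@@H](C)CCO[Si](c2ccccc2)(c2ccccc2)C(C)(C)C)C#C[Si](C)(C)C | intermediate
20 | (4aR,8R)-8-[(3R)-5-(TBDPS-oxy)-3-methylpentyl]-4,4,7-trimethyl-1-(trimethylsilyl)-4,4a,5,8-tetrahydronaphthalen-2(3H)-one | O=C1CC(C)(C)[C@H]2CC=C(C)[C@@H](CC[C@@H](C)CCO[Si](c3ccccc3)(c3ccccc3)C(C)(C)C)C2=C1[Si](C)(C)C | intermediate
21 | (4aR,8R)-8-[(3R)-5-(TBDPS-oxy)-3-methylpentyl]-4,4,7-trimethyl-4,4a,5,8-tetrahydronaphthalen-2(3H)-one | O=C1CC(C)(C)[C@H]2CC=C(C)[C@@H](CC[C@@H](C)CCO[Si](c3ccccc3)(c3ccccc3)C(C)(C)C)C2=C1 | intermediate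
22 | trimethylsilyl enol ether (C1=C2) of 23 | C[Si](C)(C)OC=1CC(C)(C)[C@H]2CC=C(C)[C@@H](CC[C@@H](C)CCO[Si](c3ccccc3)(c3ccccc3)C(C)(C)C)[C@@]2(C)C=1 | intermediate
23 | (4aR,8R,8aS)-8-[(3R)-5-(TBDPS-oxy)-3-methylpentyl]-4,4,7,8a-tetramethyl-3,4,4a,5,8,8a-hexahydronaphthalen-2(1H)-one | O=C1CC(C)(C)[C@H]2CC=C(C)[C@@H](CC[C@@H](C)CCO[Si](c3ccccc3)(c3ccccc3)C(C)(C)C)[C@@]2(C)C1 | intermediate
24 | (2S,4aR,8R,8aS)-8-[(3R)-5-(TBDPS-oxy)-3-methylpentyl]-4,4,7,8a-tetramethyl-1,2,3,4,4a,5,8,8a-octahydronaphthalen-2-ol | O[C@H]1CC(C)(C)[C@H]2CC=C(C)[C@@H](CC[C@@H](C)CCO[Si](c3ccccc3)(c3ccccc3)C(C)(C)C)[C@@]2(C)C1 | intermediate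
25 | angelic acid, (Z)-2-methylbut-2-enoic acid | C/C=C(/C)C(=O)O | starting material
26 | angelic 2,4,6-trichlorobenzoic mixed anhydride | C/C=C(/C)C(=O)OC(=O)c1c(Cl)cc(Cl)cc1Cl | intermediate
27 | angelate of 24 (C15 TBDPS ether) | C/C=C(/C)C(=O)O[C@H]1CC(C)(C)[C@H]2CC=C(C)[C@@H](CC[C@@H](C)CCO[Si](c3ccccc3)(c3ccccc3)C(C)(C)C)[C@@]2(C)C1 | intermediate
28 | angelate with free C15 alcohol | C/C=C(/C)C(=O)O[C@H]1CC(C)(C)[C@H]2CC=C(C)[C@@H](CC[C@@H](C)CCO)[C@@]2(C)C1 | intermediate
29 | angelate C15 aldehyde | C/C=C(/C)C(=O)O[C@H]1CC(C)(C)[C@H]2CC=C(C)[C@@H](CC[C@@H](C)CC=O)[C@@]2(C)C1 | intermediate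
30 | (3R)-3-methyl-5-[(1R,4aR,7S,8aS)-2,5,5,8a-tetramethyl-7-{[(2Z)-2-methylbut-2-enoyl]oxy}-1,4,4a,5,6,7,8,8a-octahydronaphthalen-1-yl]pentanoic acid | C/C=C(/C)C(=O)O[C@H]1CC(C)(C)[C@H]2CC=C(C)[C@@H](CC[C@@H](C)CC(=O)O)[C@@]2(C)C1 | target

Total step count: 18. Longest linear sequence: 17 steps (steps 1–8 and 10–18) from (R)-citronellol.

Steps most likely to fail

**Step 12.**
- Risk: the hindered C2–C5 bond may fail to add oxidatively.
- Risk: the acyl rhodium intermediate may lose CO.
- Risk: beta-hydride elimination from C6 may outrun alkyne insertion.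
- Risk: metal hydrides may move the skipped unsaturation into conjugation.

Fallback, a radical ring opening followed by metathesis, sets out from 19 and comes back at 21:
- The alkyne of 19 is freed with catalytic AgNO3 in aqueous acetone to give the terminal-alkyne cyclobutanone F1.
- Condensation with O-(2,4-dinitrophenyl)hydroxylamine gives the O-aryl oxime F2.
- Visible light, eosin Y and 1,4-cyclohexadiene generate the iminyl radical. It opens the ring on the more substituted side to the C2 nitrile and the C5 radical.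
- A 6-exo-dig cyclisation with both large groups pseudo-equatorial, then hydrogen abstraction, gives the methylidenecyclohexene nitrile F3 (ring B, 5R re-set from 9R).
- CH2=CHMgBr followed by acidic hydrolysis gives the vinyl ketone F4.
- Ring-closing metathesis with the second-generation Hoveyda–Grubbs catalyst closes ring A to enone 21.

**Step 14.**
- Risk: addition to the very hindered beta carbon C10 may be too slow.
- Risk: deprotonation to the dienolate may erode C5 and C9.
- Risk: facial selectivity may be insufficient.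

Fallback, methylene transfer followed by reductive C–C cleavage, sets out from 21 and comes back at 23:
- Corey–Chaykovsky cyclopropanation with dimethylsulfoxonium methylide (Me3S(O)I, NaH, DMSO) adds the small ylide to C10 from the same open face. It closes onto C1 to give the cyclopropyl ketone F5.
- SmI2 in THF–DMPU with t-BuOH cleaves the exocyclic C1–C20 bond, the one that overlaps with the carbonyl. This leaves C20 as the beta methyl group of 23.

**Step 16.**
- Risk: the activated angeloyl group may isomerise from Z to E.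
- Risk: acylation at the temperature needed may be slow.

Fallback, construction of the Z alkene on the ester, sets out from 24 and comes back at 27:
- Esterification of 24 with 2-[bis(2,2,2-trifluoroethoxy)phosphoryl]propanoic acid (EDC, DMAP) gives the phosphonopropionate ester F6.
- Still–Gennari olefination with KN(SiMe3)2, 18-crown-6 and acetaldehyde at −78 °C gives the Z-2-methylbut-2-enoate 27.

Further compounds
F1 | step 12 | (2R)-2-[(2Z,4S,7R)-9-(TBDPS-oxy)-4-ethynyl-3,7-dimethylnon-2-en-1-yl]-3,3-dimethylcyclobutan-1-one | O=C1CC(C)(C)[C@H]1C/C=C(/C)[C@@H](CC[C@@H](C)CCO[Si](c2ccccc2)(c2ccccc2)C(C)(C)C)C#C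
F2 | step 12 | O-(2,4-dinitrophenyl) oxime of F1 (C=N isomers) | O=[N+]([O-])c1ccc(ON=C2CC(C)(C)[C@H]2C/C=C(/C)[C@@H](CC[C@@H](C)CCO[Si](c3ccccc3)(c3ccccc3)C(C)(C)C)C#C)c([N+](=O)[O-])c1
F3 | step 12 | 3-{(1R,5R)-5-[(3R)-5-(TBDPS-oxy)-3-methylpentyl]-4-methyl-6-methylidenecyclohex-3-en-1-yl}-3-methylbutanenitrile | N#CCC(C)(C)[C@H]1CC=C(C)[C@@H](CC[C@@H](C)CCO[Si](c2ccccc2)(c2ccccc2)C(C)(C)C)C1=C
F4 | step 12 | 5-{(1R,5R)-5-[(3R)-5-(TBDPS-oxy)-3-methylpentyl]-4-methyl-6-methylidenecyclohex-3-en-1-yl}-5-methylhex-1-en-3-one | C=CC(=O)CC(C)(C)[C@H]1CC=C(C)[C@@H](CC[C@@H](C)CCO[Si](c2ccccc2)(c2ccccc2)C(C)(C)C)C1=C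
F5 | step 14 | cyclopropyl ketone from 21 (C20 methylene bridging C1 and C10 on the beta face) | O=C1CC(C)(C)[C@H]2CC=C(C)[C@@H](CC[C@@H](C)CCO[Si](c4ccccc4)(c4ccccc4)C(C)(C)C)[C@]23C[C@H]13
F6 | step 16 | 2-[bis(2,2,2-trifluoroethoxy)phosphoryl]propanoate of 24 (epimers at the phosphonate carbon) | CC(C(=O)O[C@H]1CC(C)(C)[C@H]2CC=C(C)[C@@H](CC[C@@H](C)CCO[Si](c3ccccc3)(c3ccccc3)C(C)(C)C)[C@@]2(C)C1)P(=O)(OCC(F)(F)F)OCC(F)(F)F
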